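**Plan**

- Ring A is the non-phenolic ring, numbered C1 (O-aryl), C2 (isopropyl), C3 (H), C4 (OMe), C5 (CH3), C6 (H); ring B is the phenolic ring and comes from thymol.
- Enabling feature: C1 and C2 of ring A are the inner carbons of a 2,3-disubstituted butadiene with C6 and C3 as its CH2 termini, and C4/C5 are the two carbons of a dienophile, (E)-1-nitropropene, whose nitro group stands in for the C4 oxygen.
- Retrosynthesis: remove the benzyl group on ring B and the C4 O-methyl, de-aromatise ring A to the cyclohexenone and then the nitrocyclohexene, cut C3–C4 and C5–C6 ([4+2]), then cut the enol-ether C=CH2 (carbonyl methylenation) and the aryl ester C–O bond.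
- Forward: thymol is elaborated to a monobenzyl catechol, acylated with 2-isopropylacrylic acid and methylenated to the aryloxydiene; the cycloaddition closes ring A; Nef reaction, dehydrogenation, O-methylation and hydrogenolysis finish the synthesis.
- Stereochemistry: the target has no stereocentre; the two centres of the cycloadduct (trans, from the E-alkene, racemic) disappear on aromatisation.

Key step: step 12

Remark: Ar = 2-(benzyloxy)-3-isopropyl-5-methoxy-6-methylphenyl throughout. All chiral intermediates are carried as racemates, which is sufficient because their stereocentres are destroyed before the end.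

**Route**

Step 1
Reactants: 1 thymol
Product: 2 4-bromo-2-isopropyl-5-methylphenol
Conditions: NBS, MeCN, 0 °C to rt
Reagents that add atoms: N-bromosuccinimide, O=C1CCC(=O)N1Br
Why: Electrophilic aromatic bromination, where the hydroxyl group directs to its unhindered para position, so a single monobromide should result.

Step 2
Reactants: 2 4-bromo-2-isopropyl-5-methylphenol
Product: 3 2-isopropyl-4-methoxy-5-methylphenol
Conditions: NaOMe (excess), CuBr (cat.), DMF/MeOH, 110 °C; aq. HCl work-up
Reagents that add atoms: sodium methoxide, [Na+].[O-]C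
Why: Ullmann-type copper-catalysed C–O coupling of an aryl bromide with methoxide, a well-used way to turn bromophenols into methoxyphenols; the large excess of methoxide should outcompete the hindered phenoxide as nucleophile.

Step 3
Reactants: 3 2-isopropyl-4-methoxy-5-methylphenol
Product: 4 2-bromo-6-isopropyl-4-methoxy-3-methylphenol
Conditions: NBS, i-Pr2NH (cat.), CH2Cl2 (dry), 0 °C
Reagents that add atoms: N-bromosuccinimide, O=C1CCC(=O)N1Br
Why: Amine-catalysed ortho-bromination of a phenol, expected at the only free position ortho to OH (between OH and CH3) because the other free carbon is meta to OH and flanked by isopropyl and methoxy; dry, cold conditions should avoid oxidation to the quinone.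

Step 4
Reactants: 4 2-bromo-6-isopropyl-4-methoxy-3-methylphenol
Product: 5 1-(benzyloxy)-2-bromo-6-isopropyl-4-methoxy-3-methylbenzene
Conditions: BnBr, K2CO3, DMF, 50 °C
Reagents that add atoms: benzyl bromide, BrCc1ccccc1
Why: Williamson etherification of the phenoxide, which in DMF should proceed despite the two ortho substituents.

Step 5
Reactants: 5 1-(benzyloxy)-2-bromo-6-isopropyl-4-methoxy-3-methylbenzene
Product: 8 2-(benzyloxy)-3-isopropyl-5-methoxy-6-methylphenol, via aryllithium 6 (not isolated), via lithium aryltrimethoxyborate 7 (not isolated)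
Conditions: n-BuLi, THF, −78 °C; B(OMe)3, −78 °C to rt; H2O2, aq. NaOH, 0 °C to rt
Reagents that add atoms: hydrogen peroxide, OO
Why: Bromine–lithium exchange, borylation and oxidative 1,2-migration of the aryl group from boron to oxygen place the hydroxyl exactly where bromine stood, and the low temperature should suppress Wittig rearrangement of the neighbouring benzyl ether.

Step 6
Reactants: 9 diethyl isopropylmalonate
Product: 10 isopropylmalonic acid
Conditions: KOH, EtOH/H2O, reflux; aq. HCl
Reagents that add atoms: potassium hydroxide, [K+].[OH-]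
Why: Ordinary saponification of both ester groups followed by acidification.

Step 7
Reactants: 10 isopropylmalonic acid
Product: 12 2-isopropylacrylic acid (3-methyl-2-methylidenebutanoic acid), via Mannich base 11 (not isolated)
Conditions: (CH2O)n, Et2NH, EtOAc, reflux
Reagents that add atoms: paraformaldehyde (as formaldehyde), C=O
Why: Mannich condensation of the malonic acid with formaldehyde and the amine, then decarboxylative elimination of diethylamine, the standard route from monoalkylmalonic acids to 2-alkylacrylic acids.

Step 8
Reactants: 12 2-isopropylacrylic acid; 8 2-(benzyloxy)-3-isopropyl-5-methoxy-6-methylphenol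
Product: 14 Ar 3-methyl-2-methylidenebutanoate (the aryl 2-isopropylacrylate), via 2-isopropylacryloyl chloride 13 (not isolated)
Conditions: (COCl)2, DMF (cat.), CH2Cl2, 0 °C to rt, concentrate; then 8, Et3N, DMAP (cat.), CH2Cl2, 0 °C to rt
Reagents that add atoms: none
Why: Acid chloride formation followed by DMAP-catalysed O-acylation installs the hindered aryl–oxygen–carbon linkage as a simple ester, which is far easier than forming the enol ether bond directly.

Step 9
Reactants: 14 Ar 3-methyl-2-methylidenebutanoate
Product: 15 2-(ArO)-3-isopropylbuta-1,3-diene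
Conditions: Cp2TiMe2, toluene/THF, 65 °C, dark; filtration through basic alumina
Reagents that add atoms: dimethyltitanocene Cp2TiMe2, [Ti+4].[CH3-].[CH3-].c1cc[cH-]c1.c1cc[cH-]c1
Why: Petasis methylenation, in which thermally formed Cp2Ti=CH2 adds [2+2] to the ester carbonyl and cycloreverts with formation of the strong Ti=O bond; aryl esters and conjugated esters are known substrates, and the non-acidic medium suits the acid-labile 2-aryloxydiene.

Step 10
Reactants: 16 nitromethane; 17 acetaldehyde
Product: 18 1-nitropropan-2-ol (racemic)
Conditions: MeNO2 (excess), KOH (cat.), MeOH, 0 °C; AcOH quench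
Reagents that add atoms: none
Why: Henry (nitroaldol) addition of the nitronate to the aldehyde; the new carbinol centre is formed racemic and is removed in the next step.

Step 11
Reactants: 18 1-nitropropan-2-ol
Product: 20 (E)-1-nitroprop-1-ene, via hydrogen phthalate ester 19 (not isolated)
Conditions: phthalic anhydride, 150–180 °C, reduced pressure, product distilled out
Reagents that add atoms: none
Why: Acylation of the alcohol and E1cB loss of hydrogen phthalate from the α-nitro carbanion is the classical dehydration of β-nitro alcohols, and the conjugated E-alkene is the thermodynamically preferred isomer.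

Step 12
Reactants: 15 2-(ArO)-3-isopropylbuta-1,3-diene; 20 (E)-1-nitroprop-1-ene
Product: 21 racemic trans-1-(ArO)-2-isopropyl-5-methyl-4-nitrocyclohex-1-ene (4S,5S enantiomer drawn)
Conditions: 20 (3 equiv), BHT (cat.), toluene, 100 °C, sealed tube
Reagents that add atoms: none
Why: A concerted, thermally allowed suprafacial–suprafacial [4+2] cycloaddition of normal electron demand pairs the HOMO of the aryloxydiene with the LUMO of the nitroalkene; the closest known reaction type is the Diels–Alder reaction of 2-alkoxy- and 2-silyloxybutadienes with nitroalkenes used as ketene equivalents. Ring A closes as a six-membered carbocycle by intermolecular annulation, with both σ bonds formed in one step: the CH2 beside the aryloxy carbon bonds to the methyl-bearing carbon and the CH2 beside the isopropyl carbon bonds to the nitro-bearing carbon. The two new stereocentres (C4 with NO2, C5 with CH3) are fixed relative to each other by the E geometry of 20, transferred stereospecifically into the trans relationship; there is no facial bias, so the adduct is racemic, and the unsubstituted diene termini remove any endo/exo question. The step needs para regioselectivity (nitro 1,4 to aryloxy): the oxygen lone pair puts the largest HOMO coefficient on the CH2 of the enol-ether half, which pairs with the β carbon of the nitroalkene carrying the largest LUMO coefficient, and this donor is expected to outweigh the weak opposing bias of the isopropyl group. The s-cis conformer of a 2,3-disubstituted butadiene is readily populated, and the neutral medium with BHT protects the enol ether and restrains radical polymerisation.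

Step 13
Reactants: 21 trans-1-(ArO)-2-isopropyl-5-methyl-4-nitrocyclohex-1-ene
Product: 23 4-(ArO)-3-isopropyl-6-methylcyclohex-3-en-1-one (racemic), via sodium nitronate 22 (not isolated)
Conditions: NaOMe, MeOH, 0 °C; then aq. TiCl3, NH4OAc buffer (pH about 5–6), THF/H2O, 0 °C to rt
Reagents that add atoms: water, O
Why: Reductive Nef reaction, in which the nitronate is reduced by trivalent titanium to the imine and hydrolysed to the ketone; the buffered, near-neutral medium is chosen so that the tetrasubstituted aryl enol ether should survive, and the remaining methyl-bearing centre need not be controlled.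

Step 14
Reactants: 23 4-(ArO)-3-isopropyl-6-methylcyclohex-3-en-1-one
Product: 24 4-(ArO)-5-isopropyl-2-methylphenol
Conditions: DDQ (1.05 equiv), 1,4-dioxane (dry), rt
Reagents that add atoms: none
Why: Dehydrogenative aromatisation, in which DDQ takes a hydride from the doubly allylic CH2 of the dienol tautomer (cation stabilised by the aryloxy or hydroxy oxygen) and proton loss gives the phenol; one equivalent in a dry solvent should prevent further oxidation to a quinone, and the last stereocentre is erased.

Step 15
Reactants: 24 4-(ArO)-5-isopropyl-2-methylphenol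
Product: 25 1-(ArO)-2-isopropyl-4-methoxy-5-methylbenzene (benzyl ether of the target)
Conditions: MeI, K2CO3, acetone, 50 °C
Reagents that add atoms: iodomethane, CI
Why: Williamson O-methylation of the only free phenol in the molecule.

Step 16
Reactants: 25 1-(ArO)-2-isopropyl-4-methoxy-5-methylbenzene
Product: 26 6-isopropyl-2-(2-isopropyl-4-methoxy-5-methylphenoxy)-4-methoxy-3-methylphenol (CNP0271085.0)
Conditions: H2 (1 atm), 10% Pd/C, EtOAc/EtOH, rt
Reagents that add atoms: none
Why: Catalytic hydrogenolysis cleaves the benzylic C–O bond only; the diaryl ether and methyl ethers are inert under these conditions.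

**Compound list**

1 | thymol (2-isopropyl-5-methylphenol) | Cc1ccc(C(C)C)c(O)c1 | starting material
2 | 4-bromo-2-isopropyl-5-methylphenol | Cc1cc(O)c(C(C)C)cc1Br | intermediate
3 | 2-isopropyl-4-methoxy-5-methylphenol | COc1cc(C(C)C)c(O)cc1C | intermediate
4 | 2-bromo-6-isopropyl-4-methoxy-3-methylphenol | COc1cc(C(C)C)c(O)c(Br)c1C | intermediate
5 | 1-(benzyloxy)-2-bromo-6-isopropyl-4-methoxy-3-methylbenzene | COc1cc(C(C)C)c(OCc2ccccc2)c(Br)c1C | intermediate
6 | [2-(benzyloxy)-3-isopropyl-5-methoxy-6-methylphenyl]lithium (not isolated) | COc1cc(C(C)C)c(OCc2ccccc2)c([Li])c1C | intermediate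
7 | lithium [2-(benzyloxy)-3-isopropyl-5-methoxy-6-methylphenyl]trimethoxyborate (not isolated) | [Li+].CO[B-](OC)(OC)c1c(C)c(OC)cc(C(C)C)c1OCc1ccccc1 | intermediate
8 | 2-(benzyloxy)-3-isopropyl-5-methoxy-6-methylphenol (ArOH) | COc1cc(C(C)C)c(OCc2ccccc2)c(O)c1C | intermediate
9 | diethyl isopropylmalonate | CCOC(=O)C(C(C)C)C(=O)OCC | starting material
10 | isopropylmalonic acid | CC(C)C(C(=O)O)C(=O)O | intermediate
11 | 2-[(diethylamino)methyl]-2-isopropylmalonic acid (not isolated) | CCN(CC)CC(C(C)C)(C(=O)O)C(=O)O | intermediate
12 | 2-isopropylacrylic acid (3-methyl-2-methylidenebutanoic acid) | C=C(C(C)C)C(=O)O | intermediate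
13 | 2-isopropylacryloyl chloride (not isolated) | C=C(C(C)C)C(=O)Cl | intermediate
14 | 2-(benzyloxy)-3-isopropyl-5-methoxy-6-methylphenyl 3-methyl-2-methylidenebutanoate | C=C(C(C)C)C(=O)Oc1c(C)c(OC)cc(C(C)C)c1OCc1ccccc1 | intermediate
15 | 2-(benzyloxy)-1-isopropyl-5-methoxy-4-methyl-3-[(3-isopropylbuta-1,3-dien-2-yl)oxy]benzene | C=C(C(C)C)C(=C)Oc1c(C)c(OC)cc(C(C)C)c1OCc1ccccc1 | intermediate
16 | nitromethane | C[N+](=O)[O-] | starting material
17 | acetaldehyde | CC=O | starting material
18 | 1-nitropropan-2-ol (racemic) | CC(O)C[N+](=O)[O-] | intermediate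
19 | 2-{[(1-nitropropan-2-yl)oxy]carbonyl}benzoic acid (racemic, not isolated) | CC(C[N+](=O)[O-])OC(=O)c1ccccc1C(=O)O | intermediate
20 | (E)-1-nitroprop-1-ene | C/C=C/[N+](=O)[O-] | intermediate
21 | racemic trans-1-(ArO)-2-isopropyl-5-methyl-4-nitrocyclohex-1-ene (4S,5S enantiomer drawn) | COc1cc(C(C)C)c(OCc2ccccc2)c(OC2=C(C(C)C)C[C@H]([N+](=O)[O-])[C@@H](C)C2)c1C | intermediate
22 | sodium nitronate of 21 (racemic, not isolated) | COc1cc(C(C)C)c(OCc2ccccc2)c(OC2=C(C(C)C)CC(=[N+]([O-])[O-])C(C)C2)c1C.[Na+] | intermediate
23 | 4-(ArO)-3-isopropyl-6-methylcyclohex-3-en-1-one (racemic) | COc1cc(C(C)C)c(OCc2ccccc2)c(OC2=C(C(C)C)CC(=O)C(C)C2)c1C | intermediate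
24 | 4-(ArO)-5-isopropyl-2-methylphenol | COc1cc(C(C)C)c(OCc2ccccc2)c(Oc2cc(C)c(O)cc2C(C)C)c1C | intermediate
25 | 2-(benzyloxy)-1-isopropyl-3-(2-isopropyl-4-methoxy-5-methylphenoxy)-5-methoxy-4-methylbenzene | COc1cc(C(C)C)c(OCc2ccccc2)c(Oc2cc(C)c(OC)cc2C(C)C)c1C | intermediate
26 | 6-isopropyl-2-(2-isopropyl-4-methoxy-5-methylphenoxy)-4-methoxy-3-methylphenol (CNP0271085.0) | COc1cc(C(C)C)c(Oc2c(C)c(OC)cc(C(C)C)c2O)cc1C | target

**Step count**

Total: 16 steps. Longest linear sequence: 12 steps from thymol (steps 1–5, 8, 9, 12–16).

**Steps most likely to fail, with fallbacks**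

Step 12 (cycloaddition). The isopropyl group polarises the diene against the aryloxy group, so regiocontrol may erode. The nitroalkene may also react as a 4π heterodiene with the enol ether, or polymerise at the temperature required. The fallback uses an acyl-activated alkyne, so the adduct is already one oxidation level from the arene and no nitro group is involved. It sets out from diene 15, which is heated with pent-3-yn-2-one (toluene, 110 °C) to give 1-[4-(ArO)-5-isopropyl-2-methylcyclohexa-1,4-dien-1-yl]ethan-1-one F4, with the acetyl group para to the aryloxy group by the same polarisation. DDQ at room temperature should aromatise this to 1-[4-(ArO)-5-isopropyl-2-methylphenyl]ethan-1-one F5. Baeyer–Villiger oxidation (mCPBA, NaHCO3, CH2Cl2), with migration of the electron-rich aryl group, gives 4-(ArO)-5-isopropyl-2-methylphenyl acetate F6. Methanolysis (K2CO3, MeOH) returns to the route at phenol 24.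

Step 13 (Nef reaction). The aqueous titanium medium may hydrolyse the aryl enol ether, releasing the ring B phenol and a diketone, or the nitronate may be reduced incompletely. The fallback aromatises first, so the sensitive enol ether becomes a robust diaryl ether before nitrogen is exchanged for oxygen. It sets out from adduct 21, which is dehydrogenated with excess DDQ (chlorobenzene, 100 °C) to 1-(ArO)-2-isopropyl-5-methyl-4-nitrobenzene F7. Reduction with Fe powder and NH4Cl (EtOH/H2O, 70 °C) leaves the benzyl ether intact and gives 4-(ArO)-5-isopropyl-2-methylaniline F8. Diazotisation (NaNO2, aq. H2SO4, 0 °C) gives 4-(ArO)-5-isopropyl-2-methylbenzenediazonium hydrogensulfate F9, and copper-mediated hydroxylation (Cu2O, Cu(NO3)2, H2O, rt) returns to the route at phenol 24.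

Step 9 (methylenation). The hindered, conjugated aryl ester may react incompletely, the titanium intermediate may expel aryloxide, or the diene may hydrolyse or polymerise during isolation. The fallback builds the enol ether carbon–oxygen bond by alkylation and creates both methylidene groups by carbonyl chemistry that avoids titanium carbenes. It sets out from phenol 8, which is alkylated with 1-bromo-3-methylbutan-2-one (K2CO3, acetone) to give 1-(ArO)-3-methylbutan-2-one F1. α-Methylenation at the aryloxy-bearing CH2 (paraformaldehyde, diisopropylammonium trifluoroacetate, THF, reflux) gives 2-(ArO)-4-methylpent-1-en-3-one F2. Peterson olefination follows: 1,2-addition of Me3SiCH2MgCl in the presence of CeCl3 (THF, −78 °C) gives 3-(ArO)-2-isopropyl-1-(trimethylsilyl)but-3-en-2-ol F3, and KH (THF, 0 °C) eliminates it under basic conditions to return to the route at diene 15.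

**Further compounds**

F1 | step 9 | 1-[2-(benzyloxy)-3-isopropyl-5-methoxy-6-methylphenoxy]-3-methylbutan-2-one | CC(C)C(=O)COc1c(C)c(OC)cc(C(C)C)c1OCc1ccccc1
F2 | step 9 | 2-[2-(benzyloxy)-3-isopropyl-5-methoxy-6-methylphenoxy]-4-methylpent-1-en-3-one | C=C(Oc1c(C)c(OC)cc(C(C)C)c1OCc1ccccc1)C(=O)C(C)C
F3 | step 9 | 3-[2-(benzyloxy)-3-isopropyl-5-methoxy-6-methylphenoxy]-2-isopropyl-1-(trimethylsilyl)but-3-en-2-ol (racemic) | C=C(Oc1c(C)c(OC)cc(C(C)C)c1OCc1ccccc1)C(O)(C(C)C)C[Si](C)(C)C
F4 | step 12 | 1-[4-(ArO)-5-isopropyl-2-methylcyclohexa-1,4-dien-1-yl]ethan-1-one | CC(=O)C1=C(C)CC(Oc2c(C)c(OC)cc(C(C)C)c2OCc2ccccc2)=C(C(C)C)C1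
F5 | step 12 | 1-[4-(ArO)-5-isopropyl-2-methylphenyl]ethan-1-one | CC(=O)c1cc(C(C)C)c(Oc2c(C)c(OC)cc(C(C)C)c2OCc2ccccc2)cc1C
F6 | step 12 | 4-(ArO)-5-isopropyl-2-methylphenyl acetate | CC(=O)Oc1cc(C(C)C)c(Oc2c(C)c(OC)cc(C(C)C)c2OCc2ccccc2)cc1C
F7 | step 13 | 1-(ArO)-2-isopropyl-5-methyl-4-nitrobenzene | Cc1cc(Oc2c(C)c(OC)cc(C(C)C)c2OCc2ccccc2)c(C(C)C)cc1[N+](=O)[O-]
F8 | step 13 | 4-(ArO)-5-isopropyl-2-methylaniline | Cc1cc(Oc2c(C)c(OC)cc(C(C)C)c2OCc2ccccc2)c(C(C)C)cc1N
F9 | step 13 | 4-(ArO)-5-isopropyl-2-methylbenzenediazonium hydrogensulfate | Cc1cc(Oc2c(C)c(OC)cc(C(C)C)c2OCc2ccccc2)c(C(C)C)cc1[N+]#N.OS(=O)(=O)[O-]
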